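**Strategy.** Everything rests on cutting the C18–C19 bond in the unbranched (CH2)15 tether between the C5–C8 diyne and C2 of the furan ring. Both carbons are plain methylenes, ten bonds from the diyne and five from the ring, so the bond carries no stereochemical or regiochemical demand and can be made last. A copper-catalysed sp3–sp3 coupling of 5-(furan-2-yl)pentylmagnesium bromide with 18-bromooctadeca-5,7-diynoic acid, its carboxyl group masked in the flask as the magnesium salt, joins a C18 and a C9 fragment and gives the unprotected target in one operation. The bromo diynoic acid comes from a Cadiot–Chodkiewicz coupling; the Grignard precursor from alkylation of 2-furyllithium.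

Key step: step 5

Remark: numbering takes the carboxyl carbon as C1 (diyne C5–C8, methylenes C9–C23, C23 on furan C2); the target has no stereocentre or double-bond geometry, and the diynes 4, 6 and 13 are handled in solution and away from light because conjugated diynes can polymerise.

Step 1
Reactants: 1 1,10-dibromodecane; 2 lithium acetylide ethylenediamine complex
Product: 3 12-bromododec-1-yne
Conditions: 1 (3 equiv), 2 (1 equiv), DMSO, 10 °C to rt; excess 1 recovered by distillation
Reagents that add atoms: none
Why: SN2 alkylation of lithium acetylide by a primary bromide in DMSO, in which the threefold excess of the symmetrical dibromide should keep substitution at the second end statistically low.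

Step 2
Reactants: 3 12-bromododec-1-yne
Product: 4 1,12-dibromododec-1-yne
Conditions: NBS (1.1 equiv), AgNO3 (cat.), acetone, rt, dark
Reagents that add atoms: N-bromosuccinimide, O=C1CCC(=O)N1Br
Why: Silver-catalysed electrophilic bromination of the terminal alkyne via a silver acetylide, which is selective for the C(sp)–H bond and should leave the primary alkyl bromide untouched.

Step 3
Reactants: 4 1,12-dibromododec-1-yne; 5 hex-5-ynoic acid
Product: 6 18-bromooctadeca-5,7-diynoic acid
Conditions: 5 (1.3 equiv), CuCl (cat.), NH2OH·HCl, 70% aq. EtNH2, MeOH, 0 °C, slow addition of 4; then cold dilute HCl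
Reagents that add atoms: none
Why: Cadiot–Chodkiewicz coupling of the copper(I) acetylide of 5 with the bromoalkyne 4 gives the unsymmetrical 1,3-diyne; slow addition of 4 and hydroxylamine (which holds copper as Cu(I)) limit homocoupling, and at 0 °C the primary C–Br bond should react with ethylamine far more slowly than the alkynyl bromide reacts at copper.

Step 4
Reactants: 7 furan; 8 1,5-dibromopentane
Product: 10 2-(5-bromopentyl)furan, via 2-furyllithium 9 (not isolated)
Conditions: n-BuLi, THF, −20 to 0 °C; then 8 (3 equiv), THF, −78 °C to rt
Reagents that add atoms: none
Why: Directed lithiation of furan at C2 (the position alpha to oxygen) followed by SN2 alkylation at one end of the dibromide used in excess, so the ring is brought in already 2-substituted.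

Step 5
Reactants: 10 2-(5-bromopentyl)furan; 6 18-bromooctadeca-5,7-diynoic acid
Product: 13 23-(furan-2-yl)tricosa-5,7-diynoic acid, via 5-(furan-2-yl)pentylmagnesium bromide 11 (not isolated), via chloromagnesium 18-bromooctadeca-5,7-diynoate 12 (not isolated)
Conditions: flask A: 10, Mg, cat. I2, THF, 40 °C; flask B: 6, MeMgCl (1.0 equiv), THF, −30 °C; then Li2CuCl4 (5 mol%), NMP (4 equiv), slow addition of A (1.5 equiv) to B, −20 to 0 °C, dark; cold 1 M HCl to pH 3
Reagents that add atoms: none
Why: Kochi-type copper-catalysed Grignard–alkyl halide cross-coupling: Li2CuCl4 is reduced by 11 to a copper(I) alkyl/cuprate, which displaces bromide at C18 of 12 in an SN2-like oxidative addition, and reductive elimination from the dialkylcopper(III) species forms the C18–C19 bond and returns copper(I). The closest known reaction type is the Li2CuCl4-catalysed coupling of alkyl Grignard reagents with halomagnesium salts of ω-bromoalkanoic acids used to build long-chain fatty acids. No ring is closed and no stereocentre is created, so only chemoselectivity is needed: substitution at the primary C–Br bond must outrun addition to the C5–C8 diyne, attack at the carboxyl group and homocoupling. The carboxyl group is secured by prior conversion into the magnesium carboxylate 12, which has no acidic proton and should not be attacked by a Grignard reagent at or below 0 °C. The dialkyl-substituted internal diyne is not expected to be carbometalated under catalytic copper at low temperature (alkynes even serve as stabilising additives in such couplings), and the furan ring has no C–H bond acidic enough for the Grignard reagent. Slow addition of 11 in THF/NMP keeps its concentration low and should limit homocoupling and halogen–metal exchange.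

**Compound list**
1 | 1,10-dibromodecane | BrCCCCCCCCCCBr | starting material
2 | lithium acetylide ethylenediamine complex | [Li+].[C-]#C.NCCN | starting material
3 | 12-bromododec-1-yne | C#CCCCCCCCCCCBr | intermediate
4 | 1,12-dibromododec-1-yne | BrC#CCCCCCCCCCCBr | intermediate
5 | hex-5-ynoic acid | OC(=O)CCCC#C | starting material
6 | 18-bromooctadeca-5,7-diynoic acid | O=C(O)CCCC#CC#CCCCCCCCCCCBr | intermediate
7 | furan | c1ccoc1 | starting material
8 | 1,5-dibromopentane | BrCCCCCBr | starting material
9 | 2-furyllithium | [Li]c1ccco1 | intermediate
10 | 2-(5-bromopentyl)furan | BrCCCCCc1ccco1 | intermediate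
11 | 5-(furan-2-yl)pentylmagnesium bromide | Br[Mg]CCCCCc1ccco1 | intermediate
12 | chloromagnesium 18-bromooctadeca-5,7-diynoate | Cl[Mg]OC(=O)CCCC#CC#CCCCCCCCCCCBr | intermediate
13 | 23-(furan-2-yl)tricosa-5,7-diynoic acid | O=C(O)CCCC#CC#CCCCCCCCCCCCCCCCc1ccco1 | target

**Step count.** Total: 5 steps. Longest linear sequence: 4 steps (1, 2, 3, 5); step 4 is a one-step branch.

**Steps most likely to fail**

1. Step 5 (key step). The alkylcopper or Grignard species may add across the conjugated diyne, the Grignard reagent may homocouple, or the magnesium carboxylate may precipitate and stall the substitution. The fallback replaces the basic organomagnesium by a neutral organoborane and the carboxylate by an ester, and forms the same C18–C19 bond under palladium catalysis. It sets out from 6 and from 9 (made from 7 as in step 4) and comes back at 13. The acid 6 would be esterified (MeOH, cat. H2SO4, rt) to methyl 18-bromooctadeca-5,7-diynoate F1. 2-Furyllithium 9 would be alkylated with 5-bromopent-1-ene (C=CCCCBr) to 2-(pent-4-en-1-yl)furan F2. Hydroboration of the terminal alkene of F2 with 9-BBN-H (THF, rt) should give 9-[5-(furan-2-yl)pentyl]-9-borabicyclo[3.3.1]nonane F3. An alkyl–alkyl Suzuki–Miyaura coupling of F1 with F3 (Pd(OAc)2, PCy3, K3PO4·H2O, THF, rt) should give methyl 23-(furan-2-yl)tricosa-5,7-diynoate F4. Saponification (LiOH, THF/H2O, rt; cold dilute acid) would then deliver 13.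

2. Step 3. Reductive homocoupling of the bromoalkyne and N-alkylation of ethylamine at the primary C–Br bond may compete with the heterocoupling. The fallback is an oxidative heterocoupling that needs neither a bromoalkyne nor a primary amine. It sets out from 3 (step 2 is skipped) and 5 and comes back at 6. Compound 3 would be coupled with a fivefold excess of 5 under Hay conditions (CuCl, TMEDA cat., O2, acetone, rt). The statistical mixture should separate by the number of carboxyl groups: the diacid dimer of 5 is removed by aqueous extraction and chromatography, and the neutral dimer of 3 by base extraction. No new compound is made on this path.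

3. Step 1. Substitution at both ends of the dibromide, and alkylation of ethylenediamine or elimination, may erode the monoalkyne. The fallback uses a chain whose two ends are already different. It sets out from 2 and commercial 10-bromodecan-1-ol (OCCCCCCCCCCBr) and comes back at 3. Alkynylation (2, 2.2 equiv, DMSO, rt) should give dodec-11-yn-1-ol F5, and Appel bromination (CBr4, PPh3, CH2Cl2, 0 °C) would then give 3.

**Further compounds**
F1 | step 5 | methyl 18-bromooctadeca-5,7-diynoate | COC(=O)CCCC#CC#CCCCCCCCCCCBr
F2 | step 5 | 2-(pent-4-en-1-yl)furan | C=CCCCc1ccco1
F3 | step 5 | 9-[5-(furan-2-yl)pentyl]-9-borabicyclo[3.3.1]nonane | C(CCCCc1ccco1)B2C3CCCC2CCC3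
F4 | step 5 | methyl 23-(furan-2-yl)tricosa-5,7-diynoate | COC(=O)CCCC#CC#CCCCCCCCCCCCCCCCc1ccco1
F0 | step 3 | none | none
F5 | step 1 | dodec-11-yn-1-ol | C#CCCCCCCCCCCO
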